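## Analysis of the target

The target 17 is an open-chain 1,7-diarylheptane. C1 carries ring A (4-hydroxy-3-methoxyphenyl), C7 carries ring B (3,4-dihydroxyphenyl), and C3 and C5 each carry an acetoxy group, with C4 as the methylene between them. C3 is R and C5 is S. Because C4 outranks C2 at C3 and C4 outranks C6 at C5, these opposite descriptors describe a syn-1,3-diol diacetate. The chain would be meso if the two rings were alike, so the molecule is chiral only through the methoxy/hydroxy difference between the rings, and each end has to be assigned to its ring with absolute control. The sensitive groups are the catechol of ring B (easily oxidised, above all in base), three phenols that acylate more readily than secondary alcohols, and two base-labile secondary acetates. The synthesis is hard for two reasons. The acetates must sit on the aliphatic oxygens while the phenols end up free, which excludes acetylation of an unprotected polyol. Each carbinol carbon is flanked by two methylene groups (C2 and C4 at C3, C4 and C6 at C5) that differ only beyond the first atom, a poor handle for most enantioselective carbonyl additions. The strategy rests on C3. It is the ester of a dialkyl carbinol, so it can come from a 1-bromoalkyl acetate whose α-acetoxy radical is joined to C2 of a ring A 2-arylethyl nucleophile under a chiral nickel catalyst. The C2–C3 bond, the C3 configuration and the C3 acetate then arrive together.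

## Retrosynthetic reasoning

Target 17 is traced back to its tri-O-benzyl ether 16 by cutting the three aryl O–benzyl bonds. Benzyl ethers are chosen because they come off by neutral hydrogenolysis, which leaves the acetates and both stereocentres alone. They also keep the phenols masked through every acylating or basic step before it.

16 is cut at C2–C3 into the bromo acetate 11 (C3 to C7 with ring B, racemic at the bromine-bearing carbon, S at the future C5) and the primary alkylzinc reagent 15 (C1, C2 and ring A). The cut is made here because C3 already carries the acetate, so the electrophile is just an aldehyde activated by acetyl bromide, and the nucleophile is a simple primary alkylzinc with no β-heteroatom. The mirror cut at C5–C6 is equivalent in principle, but the cheap three-carbon acid 1 carries ring B and the cheap two-carbon alcohol 12 carries ring A, which fits the C2–C3 cut. A cut at C3–C4 or C4–C5 would be an aldol-type bond and would leave the diol to be acetylated later. The forward reaction has to set C3 as R under catalyst control from either epimer of 11, without disturbing C5.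

11 is opened at its C–Br and acyl C–O bonds into the β-acetoxy aldehyde 9 and acetyl bromide 10. This addition costs no atoms, and the acetyl group of 10 becomes the C3 acetate of the target.

9 is traced to the homoallylic acetate 7 by restoring a terminal alkene in place of the aldehyde, and 7 to the homoallylic alcohol 6 by removing the acetyl group. The alkene is a masked aldehyde that survives acetylation, so the C5 acetate is in place before the sensitive aldehyde appears.

6 is cut at the bond between C4 and C5 into the aldehyde 4 and an allyl unit. The forward reaction is a reagent-controlled allylboration that sets C5 as S, a reliable transformation for unbranched aldehydes. The allyl carbons become C4 and C3, with one carbon lost at the ozonolysis.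

4 comes from the alcohol 3 and the benzyl ester 2 by oxidation-state adjustment, and 2 from the acid 1 by exhaustive benzylation. All seven carbons and both oxygens of the ring B end are bought with 1.

15 comes from the bromide 14 by zinc insertion, 14 from the alcohol 13 by bromination, and 13 from the phenol 12 by selective benzylation. The two-carbon arm and ring A are bought with 12.

## Alternatives that were turned down

Alternative 1: The disconnection is the C5–O bond together with the two acetal C–O bonds of the all-cis 2-phenyl-1,3-dioxane A1. In the forward step Re2O7 would transpose the allylic hydroxyl of the open-chain (3R,5E)-hept-5-ene-3,7-diol A2 from C7 to C5 in the presence of benzaldehyde dimethyl acetal A3, and the acetal would trap the syn diol as the triequatorial ring. In its favour, the step is a thermodynamic funnel: the C7 configuration of A2 need not be controlled, conjugation of the new C6=C7 alkene with ring B drives the transposition, and C5 is relayed from C3 without a second chiral reagent. On this point it is stronger than the chosen route, which relies on a catalyst to set C3 against a remote centre. Against it, the electron-rich ring B makes the C7–O bond ionise very readily, which invites elimination and arylation side reactions. C3 of A2 still needs its own asymmetric step. After A1, four more operations are needed: saturation of C6=C7 without hydrogenolysis of the cinnamyl-type C5–O bond or loss of the benzyl ethers, acetal removal, diacetylation and debenzylation. The chosen route forms the C3 acetate in the bond-forming step and ends one step after it, which is what it offers in place of thermodynamic stereocontrol.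

Alternative 2: The disconnection is the pair of alkenes C1=C2 and C6=C7 of the cis-dioxasilinane A4. In the forward step a chiral carbene complex RuCl2(L)(=CHAr), with L a C2-symmetric chiral N-heterocyclic carbene, would open the meso silylene-bridged cyclopentenediol A5 with the ring A styrene A6. In its favour, both stereocentres come from a meso compound, the syn relationship is fixed by the ring, and only the absolute sense depends on the catalyst. In stereochemical economy this is stronger than the chosen route, which uses a stoichiometric chiral borane for C5 and a catalyst for C3. Against it, the cyclopentene in A5 has little strain, so opening is reversible and competes with styrene self-metathesis. Enantioselectivity and E/Z control in such openings depend strongly on substrate. After A4, five operations remain: a second cross-metathesis to attach ring B next to a hindered silyloxy carbon, reduction of two alkenes that each flank an allylic C–O bond, silylene removal, diacetylation and debenzylation. The chosen route offers a dependable C5 centre, a convergent union of two simple fragments and a one-step endgame.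

Alternative 3: The disconnection is the ring B–C7 bond of the acetonide A7. In the forward step cathodically reduced NiBr2(dme) with a bipyridine ligand, in an undivided cell with a zinc anode, would couple the primary bromide A8 with the aryl bromide A9. In its favour, both stereocentres are bought with the syn acetonide building block A10, and the aryl–alkyl cross-electrophile coupling of a primary bromide is established. On stereochemical certainty this is clearly stronger than the chosen route. Against it, A10 has six chain carbons at the wrong oxidation levels. Its ester end must be reduced and brominated to give C7. Its hydroxymethyl end must be oxidised, olefinated with a ring A unit and saturated without loss of benzyl ethers. So most steps are functional-group changes in one long line. The electron-rich A9 adds slowly to nickel, which favours dimerisation and reduction of A8. After A7, acetonide removal, diacetylation and debenzylation are still needed. The longest line is about as long as in the chosen route, which offers instead two short branches and a key step that delivers the acetate-bearing stereocentre directly.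

Key step: step 11

Remark on the chemistry: which antipode of the bis(oxazoline) gives the 3R centre with a zinc nucleophile cannot be predicted with confidence. The ligand in step 11 is defined as the antipode that gives 3R in a pilot run; the (3S,5S) diastereomer is distinguishable from 16 without chiral analysis.

## Route

Step 1
Reactants: 1 3-(3,4-dihydroxyphenyl)propanoic acid
Product: 2 benzyl 3-[3,4-bis(benzyloxy)phenyl]propanoate
Conditions: BnBr (3.5 equiv), K2CO3, DMF, 60 °C, under N2
Reagents that add atoms: benzyl bromide, BrCc1ccccc1
Why: Williamson alkylation of both phenols and the carboxylate under K2CO3; exhaustive benzylation masks the catechol in one operation, and the benzyl ester is reduced away in the next step.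

Step 2
Reactants: 2 benzyl 3-[3,4-bis(benzyloxy)phenyl]propanoate
Product: 3 3-[3,4-bis(benzyloxy)phenyl]propan-1-ol
Conditions: LiAlH4, THF, 0 °C to rt
Reagents that add atoms: none
Why: Hydride reduction of the ester to the primary alcohol; aryl benzyl ethers are inert to LiAlH4, and the benzyl alcohol set free is removed by chromatography.

Step 3
Reactants: 3 3-[3,4-bis(benzyloxy)phenyl]propan-1-ol
Product: 4 3-[3,4-bis(benzyloxy)phenyl]propanal
Conditions: Dess–Martin periodinane, CH2Cl2, rt
Reagents that add atoms: none
Why: Dess–Martin oxidation stops at the aldehyde under near-neutral conditions and leaves the electron-rich ring and the benzyl ethers untouched.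

Step 4
Reactants: 4 3-[3,4-bis(benzyloxy)phenyl]propanal
Product: 6 (3S)-1-[3,4-bis(benzyloxy)phenyl]hex-5-en-3-ol, via homoallyl borinate 5 (not isolated)
Conditions: (+)-Ipc2B(allyl) (commercial solution, (−)-α-pinene series), Et2O, −78 °C; then NaOH, H2O2, 0 °C to rt
Reagents that add atoms: (+)-B-allyldiisopinocampheylborane, C=CCB([C@H]1C[C@H]2C[C@@H]([C@@H]1C)C2(C)C)[C@H]1C[C@H]2C[C@@H]([C@@H]1C)C2(C)C
Why: Brown allylation through a closed chair transition state; the isopinocampheyl groups of the (−)-α-pinene-derived reagent direct allyl to the Re face of the unbranched aldehyde, which sets the future C5 as S by reagent control. Oxidative work-up releases 6 from borinate 5.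

Step 5
Reactants: 6 (3S)-1-[3,4-bis(benzyloxy)phenyl]hex-5-en-3-ol
Product: 7 (3S)-1-[3,4-bis(benzyloxy)phenyl]hex-5-en-3-yl acetate
Conditions: Ac2O, pyridine, DMAP (cat.), CH2Cl2, rt
Reagents that add atoms: acetic anhydride, CC(=O)OC(C)=O
Why: DMAP-catalysed acylation of a secondary alcohol with no change at the stereocentre; this acetate is the C5 acetate of the target and is never removed.

Step 6
Reactants: 7 (3S)-1-[3,4-bis(benzyloxy)phenyl]hex-5-en-3-yl acetate
Product: 9 (3S)-5-[3,4-bis(benzyloxy)phenyl]-1-oxopentan-3-yl acetate, via ozonide 8 (not isolated)
Conditions: O3, CH2Cl2, −78 °C (Sudan Red 7B end point); then PPh3, −78 °C to rt; rapid chromatography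
Reagents that add atoms: ozone, [O-][O+]=O
Why: Ozonolysis of the monosubstituted alkene, which reacts with ozone far faster than the dialkoxyarene, gives ozonide 8. PPh3 reduces it under neutral conditions, so the β-acetoxy aldehyde is not exposed to base and should not lose acetic acid.

Step 7
Reactants: 9 (3S)-5-[3,4-bis(benzyloxy)phenyl]-1-oxopentan-3-yl acetate, 10 acetyl bromide
Product: 11 (3S)-5-[3,4-bis(benzyloxy)phenyl]-1-bromopentane-1,3-diyl diacetate (both C1 epimers)
Conditions: 10 (1.0 equiv), ZnBr2 (2 mol %), CH2Cl2, −20 to 0 °C; volatiles removed, used crude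
Reagents that add atoms: none
Why: ZnBr2-catalysed addition of an acyl bromide across an aldehyde C=O is the standard, atom-economic entry to 1-bromoalkyl esters. The new bromine-bearing centre forms as both epimers, which does not matter because step 11 erases it.

Step 8
Reactants: 12 2-(4-hydroxy-3-methoxyphenyl)ethanol
Product: 13 2-[4-(benzyloxy)-3-methoxyphenyl]ethanol
Conditions: BnBr (1.1 equiv), K2CO3, acetone, reflux
Reagents that add atoms: benzyl bromide, BrCc1ccccc1
Why: Williamson etherification; K2CO3 deprotonates the phenol but not the primary alcohol, so benzylation is chemoselective for the phenolic oxygen.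

Step 9
Reactants: 13 2-[4-(benzyloxy)-3-methoxyphenyl]ethanol
Product: 14 1-(benzyloxy)-4-(2-bromoethyl)-2-methoxybenzene
Conditions: CBr4, PPh3, CH2Cl2, 0 °C
Reagents that add atoms: tetrabromomethane, BrC(Br)(Br)Br
Why: The Appel reaction converts the primary alcohol into the bromide under neutral conditions that do not affect the aryl ethers.

Step 10
Reactants: 14 1-(benzyloxy)-4-(2-bromoethyl)-2-methoxybenzene
Product: 15 {2-[4-(benzyloxy)-3-methoxyphenyl]ethyl}zinc bromide (titrated solution in DMA)
Conditions: Zn dust, I2 (5 mol %), DMA, 70 °C
Reagents that add atoms: zinc, [Zn]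
Why: Direct oxidative insertion of iodine-activated zinc into a primary alkyl bromide in a polar aprotic solvent; ether groups are tolerated, and the reagent is kept and used as a solution.

Step 11
Reactants: 11 (3S)-5-[3,4-bis(benzyloxy)phenyl]-1-bromopentane-1,3-diyl diacetate (both C1 epimers), 15 {2-[4-(benzyloxy)-3-methoxyphenyl]ethyl}zinc bromide
Product: 16 (3R,5S)-1-[4-(benzyloxy)-3-methoxyphenyl]-7-[3,4-bis(benzyloxy)phenyl]heptane-3,5-diyl diacetate
Conditions: 15 (1.5 equiv, slow addition), NiBr2(dme) (10 mol %), C2-symmetric 2,2'-(propane-2,2-diyl)bis(4-phenyl-4,5-dihydrooxazole) (12 mol %, antipode chosen for the 3R centre), THF/DMA, −10 °C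
Reagents that add atoms: none
Why: Proposed new method: the NiBr2(dme)–bis(oxazoline) complex is alkylated by 15 to a chiral alkylnickel bromide of divalent nickel, while a monovalent nickel species abstracts bromine from either C1 epimer of 11 and so erases that centre as a planar α-acetoxyalkyl radical stabilised by the adjacent oxygen. The radical is captured by the divalent alkylnickel complex to give a trivalent dialkylnickel species, which reductively eliminates the C2–C3 bond and returns monovalent nickel to the chain; no ring is closed. The closest known reaction types are the nickel/bis(oxazoline) enantioconvergent alkyl–alkyl coupling of racemic 1-bromoalkyl esters with alkylnickel species generated from terminal alkenes and a hydrosilane, and enantioconvergent Negishi couplings of primary alkylzinc halides with other racemic α-heteroatom-substituted alkyl halides; the pairing of a 1-bromoalkyl ester with an alkylzinc reagent is the untested element. The new C3 centre is set by the ligand during radical capture and reductive elimination, with the acetate carbonyl acting as a second binding point on nickel that lets the ligand tell the C2 and C4 methylene arms apart. The step needs catalyst control strong enough to override any 1,3-induction from the C5 acetate, and it needs the radical pathway to outrun ionic substitution at the acetal-type carbon, which low temperature and slow addition of 15 should favour. The C5 acetate sits γ to the radical and cannot leave by β-scission, and since both esters of 11 are acetates, any acyl exchange between the two oxygens changes nothing. Because C5 is already fixed, a shortfall in selectivity would show as the separable (3S,5S) diastereomer and not as the enantiomer.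

Step 12
Reactants: 16 (3R,5S)-1-[4-(benzyloxy)-3-methoxyphenyl]-7-[3,4-bis(benzyloxy)phenyl]heptane-3,5-diyl diacetate
Product: 17 (3R,5S)-7-(3,4-dihydroxyphenyl)-1-(4-hydroxy-3-methoxyphenyl)heptane-3,5-diyl diacetate
Conditions: H2 (1 atm), 10% Pd/C, EtOAc, rt; filtration under argon
Reagents that add atoms: none
Why: Hydrogenolysis of three aryl benzyl ethers over Pd/C under neutral conditions; the acetates at C3 and C5 are neither benzylic nor allylic and should stay in place, and no stereocentre is touched.

## Compound list

1 | 3-(3,4-dihydroxyphenyl)propanoic acid | O=C(O)CCc1ccc(O)c(O)c1 | starting material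
2 | benzyl 3-[3,4-bis(benzyloxy)phenyl]propanoate | O=C(OCc1ccccc1)CCc1ccc(OCc2ccccc2)c(OCc2ccccc2)c1 | intermediate
3 | 3-[3,4-bis(benzyloxy)phenyl]propan-1-ol | OCCCc1ccc(OCc2ccccc2)c(OCc2ccccc2)c1 | intermediate
4 | 3-[3,4-bis(benzyloxy)phenyl]propanal | O=CCCc1ccc(OCc2ccccc2)c(OCc2ccccc2)c1 | intermediate
5 | (3S)-1-[3,4-bis(benzyloxy)phenyl]hex-5-en-3-yl diisopinocampheylborinate (not isolated) | C=CC[C@H](CCc1ccc(OCc2ccccc2)c(OCc2ccccc2)c1)OB([C@H]1C[C@H]2C[C@@H]([C@@H]1C)C2(C)C)[C@H]1C[C@H]2C[C@@H]([C@@H]1C)C2(C)C | intermediate
6 | (3S)-1-[3,4-bis(benzyloxy)phenyl]hex-5-en-3-ol | C=CC[C@H](CCc1ccc(OCc2ccccc2)c(OCc2ccccc2)c1)O | intermediate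
7 | (3S)-1-[3,4-bis(benzyloxy)phenyl]hex-5-en-3-yl acetate | C=CC[C@H](CCc1ccc(OCc2ccccc2)c(OCc2ccccc2)c1)OC(C)=O | intermediate
8 | (2S)-4-[3,4-bis(benzyloxy)phenyl]-1-(1,2,4-trioxolan-3-yl)butan-2-yl acetate, both epimers at the trioxolane carbon (not isolated) | CC(=O)O[C@@H](CCc1ccc(OCc2ccccc2)c(OCc2ccccc2)c1)CC1OCOO1 | intermediate
9 | (3S)-5-[3,4-bis(benzyloxy)phenyl]-1-oxopentan-3-yl acetate | CC(=O)O[C@@H](CCc1ccc(OCc2ccccc2)c(OCc2ccccc2)c1)CC=O | intermediate
10 | acetyl bromide | CC(=O)Br | starting material
11 | (3S)-5-[3,4-bis(benzyloxy)phenyl]-1-bromopentane-1,3-diyl diacetate, both C1 epimers | CC(=O)OC(Br)C[C@H](CCc1ccc(OCc2ccccc2)c(OCc2ccccc2)c1)OC(C)=O | intermediate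
12 | 2-(4-hydroxy-3-methoxyphenyl)ethanol | COc1cc(CCO)ccc1O | starting material
13 | 2-[4-(benzyloxy)-3-methoxyphenyl]ethanol | COc1cc(CCO)ccc1OCc1ccccc1 | intermediate
14 | 1-(benzyloxy)-4-(2-bromoethyl)-2-methoxybenzene | COc1cc(CCBr)ccc1OCc1ccccc1 | intermediate
15 | {2-[4-(benzyloxy)-3-methoxyphenyl]ethyl}zinc bromide | COc1cc(CC[Zn]Br)ccc1OCc1ccccc1 | intermediate
16 | (3R,5S)-1-[4-(benzyloxy)-3-methoxyphenyl]-7-[3,4-bis(benzyloxy)phenyl]heptane-3,5-diyl diacetate | COc1cc(CC[C@H](C[C@H](CCc2ccc(OCc3ccccc3)c(OCc3ccccc3)c2)OC(C)=O)OC(C)=O)ccc1OCc1ccccc1 | intermediate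
17 | (3R,5S)-7-(3,4-dihydroxyphenyl)-1-(4-hydroxy-3-methoxyphenyl)heptane-3,5-diyl diacetate (chain numbered from ring A) | COc1cc(CC[C@H](C[C@H](CCc2ccc(O)c(O)c2)OC(C)=O)OC(C)=O)ccc1O | target

## Step count and uncertain steps

Total step count: 12. Longest linear sequence: 9 steps (steps 1 to 7, 11 and 12); the ring A branch (steps 8 to 10) joins at step 11.

**Step 11 (key step, Proposed new method).** The most likely failure is loss of stereocontrol at C3 through an uncatalysed ionic pathway. ZnBr2 accumulates during the coupling and can ionise the bromo acetate to an acyloxy-stabilised cation, which the alkylzinc reagent would alkylate without the ligand. A mismatch between the catalyst and the C5 acetate, reduction or elimination of the C–Br bond, and β-hydride elimination from the alkylnickel intermediate are further risks.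

Fallback with known chemistry only, setting out from 6 and returning at 16:
- 6 is silylated (TBSCl, imidazole, DMF) to tert-butyl({(3S)-1-[3,4-bis(benzyloxy)phenyl]hex-5-en-3-yl}oxy)dimethylsilane F1.
- F1 is ozonised as in step 6 to (3S)-5-[3,4-bis(benzyloxy)phenyl]-3-[(tert-butyldimethylsilyl)oxy]pentanal F2.
- Bromide 14 is converted with magnesium turnings in THF into {2-[4-(benzyloxy)-3-methoxyphenyl]ethyl}magnesium bromide F3.
- F3 adds to F2 at −78 °C to give (5S)-1-[4-(benzyloxy)-3-methoxyphenyl]-7-[3,4-bis(benzyloxy)phenyl]-5-[(tert-butyldimethylsilyl)oxy]heptan-3-ol F4 as both C3 epimers.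
- Dess–Martin oxidation gives the corresponding heptan-3-one F5.
- HF·pyridine in THF removes the silyl group to give (5S)-1-[4-(benzyloxy)-3-methoxyphenyl]-7-[3,4-bis(benzyloxy)phenyl]-5-hydroxyheptan-3-one F6.
- Narasaka–Prasad reduction (Et2BOMe, NaBH4, THF/MeOH, −78 °C) of the boron chelate should give the syn diol (3R,5S)-1-[4-(benzyloxy)-3-methoxyphenyl]-7-[3,4-bis(benzyloxy)phenyl]heptane-3,5-diol F7.
- Acetylation of F7 under the conditions of step 5 gives 16, with the benzyl ethers keeping the phenols out of the acylation.

**Step 7.** The likely failures are elimination of acetic acid from the β-acetoxy aldehyde after ZnBr2-promoted enolisation, acylative cleavage of an aryl benzyl ether by acetyl bromide with ZnBr2 if time or temperature is exceeded, and hydrolysis of the moisture-sensitive product. Fallback, setting out from 9 and returning at 11: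
- 9 is converted with Ac2O and catalytic Bi(OTf)3 in MeCN at 0 °C into the acylal (3S)-5-[3,4-bis(benzyloxy)phenyl]pentane-1,1,3-triyl triacetate F8, which can be purified and stored.
- Me3SiBr in CH2Cl2 at 0 °C exchanges one geminal acetate for bromide and gives 11 after removal of volatiles. This is the type of exchange that turns anomeric acetates into glycosyl bromides.

**Step 6.** The likely failures are over-oxidation of the electron-rich 3,4-bis(benzyloxy)phenyl ring or of the benzylic C–H bonds by excess ozone, and β-elimination of the product during work-up. Fallback, setting out from 7 and returning at 9: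
- Dihydroxylation with OsO4 (cat.) and N-methylmorpholine N-oxide in acetone/water gives (3S)-1-[3,4-bis(benzyloxy)phenyl]-5,6-dihydroxyhexan-3-yl acetate F9 (both C5 epimers).
- NaIO4 in buffered THF/water cleaves the glycol to 9, with no oxidant strong enough to attack the arene.

**Step 4.** The likely failure is incomplete facial selectivity, since unbranched aldehydes are the least selective substrates for the allylborane. C5 fixes the absolute configuration of the whole molecule; the only later correction is that step 11 turns the minor enantiomer mainly into a separable diastereomer. Fallback, setting out from 3 and returning at 6: iridium-catalysed transfer-hydrogenative allylation (Krische allylation) of alcohol 3 with allyl acetate, [Ir(cod)Cl]2, a chiral bisphosphine of the antipode that gives the S alcohol, Cs2CO3 and 3-nitrobenzoic acid in THF at 100 °C. The catalyst dehydrogenates 3 to 4 and allylates it in the same cycle, so this route also bypasses step 3 and makes no new isolated compound.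

## Further compounds

F1 | step 11 | tert-butyl({(3S)-1-[3,4-bis(benzyloxy)phenyl]hex-5-en-3-yl}oxy)dimethylsilane | C=CC[C@H](CCc1ccc(OCc2ccccc2)c(OCc2ccccc2)c1)O[Si](C)(C)C(C)(C)C
F2 | step 11 | (3S)-5-[3,4-bis(benzyloxy)phenyl]-3-[(tert-butyldimethylsilyl)oxy]pentanal | O=CC[C@H](CCc1ccc(OCc2ccccc2)c(OCc2ccccc2)c1)O[Si](C)(C)C(C)(C)C
F3 | step 11 | {2-[4-(benzyloxy)-3-methoxyphenyl]ethyl}magnesium bromide | COc1cc(CC[Mg]Br)ccc1OCc1ccccc1
F4 | step 11 | (5S)-1-[4-(benzyloxy)-3-methoxyphenyl]-7-[3,4-bis(benzyloxy)phenyl]-5-[(tert-butyldimethylsilyl)oxy]heptan-3-ol, both C3 epimers | COc1cc(CCC(O)C[C@H](CCc2ccc(OCc3ccccc3)c(OCc3ccccc3)c2)O[Si](C)(C)C(C)(C)C)ccc1OCc1ccccc1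
F5 | step 11 | (5S)-1-[4-(benzyloxy)-3-methoxyphenyl]-7-[3,4-bis(benzyloxy)phenyl]-5-[(tert-butyldimethylsilyl)oxy]heptan-3-one | COc1cc(CCC(=O)C[C@H](CCc2ccc(OCc3ccccc3)c(OCc3ccccc3)c2)O[Si](C)(C)C(C)(C)C)ccc1OCc1ccccc1
F6 | step 11 | (5S)-1-[4-(benzyloxy)-3-methoxyphenyl]-7-[3,4-bis(benzyloxy)phenyl]-5-hydroxyheptan-3-one | COc1cc(CCC(=O)C[C@H](CCc2ccc(OCc3ccccc3)c(OCc3ccccc3)c2)O)ccc1OCc1ccccc1
F7 | step 11 | (3R,5S)-1-[4-(benzyloxy)-3-methoxyphenyl]-7-[3,4-bis(benzyloxy)phenyl]heptane-3,5-diol | COc1cc(CC[C@H](C[C@H](CCc2ccc(OCc3ccccc3)c(OCc3ccccc3)c2)O)O)ccc1OCc1ccccc1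
F8 | step 7 | (3S)-5-[3,4-bis(benzyloxy)phenyl]pentane-1,1,3-triyl triacetate | CC(=O)OC(OC(C)=O)C[C@H](CCc1ccc(OCc2ccccc2)c(OCc2ccccc2)c1)OC(C)=O
F9 | step 6 | (3S)-1-[3,4-bis(benzyloxy)phenyl]-5,6-dihydroxyhexan-3-yl acetate, both C5 epimers | OCC(O)C[C@H](CCc1ccc(OCc2ccccc2)c(OCc2ccccc2)c1)OC(C)=O
F0 | step 4 | none | none
A1 | alternative 1 | all-cis 2-phenyl-4-{2-[4-(benzyloxy)-3-methoxyphenyl]ethyl}-6-{(E)-2-[3,4-bis(benzyloxy)phenyl]ethenyl}-1,3-dioxane, C3 and C5 as in the target | COc1cc(CC[C@@H]2C[C@H](/C=C/c3ccc(OCc4ccccc4)c(OCc4ccccc4)c3)O[C@H](c3ccccc3)O2)ccc1OCc1ccccc1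
A2 | alternative 1 | (3R,5E)-1-[4-(benzyloxy)-3-methoxyphenyl]-7-[3,4-bis(benzyloxy)phenyl]hept-5-ene-3,7-diol, both C7 epimers | COc1cc(CC[C@@H](O)C/C=C/C(O)c2ccc(OCc3ccccc3)c(OCc3ccccc3)c2)ccc1OCc1ccccc1
A3 | alternative 1 | benzaldehyde dimethyl acetal | COC(OC)c1ccccc1
A4 | alternative 2 | cis-2,2-di-tert-butyl-4-{(E)-2-[4-(benzyloxy)-3-methoxyphenyl]ethenyl}-6-ethenyl-1,3,2-dioxasilinane, C3 and C5 as in the target | COc1cc(/C=C/[C@@H]2C[C@H](C=C)O[Si](C(C)(C)C)(C(C)(C)C)O2)ccc1OCc1ccccc1
A5 | alternative 2 | meso-3,3-di-tert-butyl-2,4-dioxa-3-silabicyclo[3.2.1]oct-6-ene | CC(C)(C)[Si]1(C(C)(C)C)O[C@H]2C[C@H](C=C2)O1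
A6 | alternative 2 | 1-(benzyloxy)-4-ethenyl-2-methoxybenzene | COc1cc(C=C)ccc1OCc1ccccc1
A7 | alternative 3 | (4R,6S)-4-{2-[4-(benzyloxy)-3-methoxyphenyl]ethyl}-6-{2-[3,4-bis(benzyloxy)phenyl]ethyl}-2,2-dimethyl-1,3-dioxane | COc1cc(CC[C@@H]2C[C@H](CCc3ccc(OCc4ccccc4)c(OCc4ccccc4)c3)OC(C)(C)O2)ccc1OCc1ccccc1
A8 | alternative 3 | (4R,6R)-4-{2-[4-(benzyloxy)-3-methoxyphenyl]ethyl}-6-(2-bromoethyl)-2,2-dimethyl-1,3-dioxane (cis) | COc1cc(CC[C@@H]2C[C@H](CCBr)OC(C)(C)O2)ccc1OCc1ccccc1
A9 | alternative 3 | 4-bromo-1,2-bis(benzyloxy)benzene | Brc1ccc(OCc2ccccc2)c(OCc2ccccc2)c1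
A10 | alternative 3 | tert-butyl 2-[(4R,6S)-6-(hydroxymethyl)-2,2-dimethyl-1,3-dioxan-4-yl]acetate | OC[C@@H]1C[C@H](CC(=O)OC(C)(C)C)OC(C)(C)O1
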